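Ring numbering used throughout: C1 bears CO2Me, C1=C2 is the ring alkene, C3 bears OAc, C4 and C5 bear the two (R)-2-methylbutanoates, C6 is the CH2.
Retrosynthesis: the three esters come off, the trans-4,5-dioxygen pair is traced back through the cis-3-hydroxy-4,5-epoxide to a C4=C5 alkene, and the cyclohexa-1,4-diene is cut at C1=C2 and at C4–C5 (as C4=C5) into two three-carbon pieces, an (S)-2-silyloxybut-3-enal (C2–C3–C4) and an allyl-bearing ester ylide (C5–C6–C1).
What allows this: C1=C2 is the double bond of a ring enoate (retron of a stabilised-ylide olefination at C1), and the trans-diester on ring carbons C4/C5 is the retron of a ring alkene; the two flank the single carbinol carbon C3.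
Forward: one flask olefinates the aldehyde (C1=C2) and closes the six-membered ring by metathesis (C4–C5, made as C4=C5); the silyl group on O3 and the extra unsaturation are then removed by desilylation, directed epoxidation and epoxide opening, and the esters are put on.
Stereochemistry: C3 comes from the chiral-pool butenediol, C4 from hydroxyl-directed syn epoxidation, C5 from inverting carboxylate attack on the epoxide, and the side-chain centres from the purchased (R)-acid.

Key step: step 5

Assumption: both 2-methylbutanoyl groups are read as (R)-configured, and the enantiopure (R)-acid and the (S)-butenediol are taken as purchasable.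

Step 1
Reactants: 1 (2S)-but-3-ene-1,2-diol
Product: 2 (3S)-3,4-bis[(tert-butyldimethylsilyl)oxy]but-1-ene
Conditions: TBSCl (2.3 equiv), imidazole, DMF, 0 °C to rt
Reagents that add atoms: tert-butyldimethylsilyl chloride, CC(C)(C)[Si](C)(C)Cl
Why: Exhaustive silyl ether formation (silylation with a silyl chloride and imidazole) protects both hydroxyls without touching the C–O stereocentre, which becomes ring carbon C3.

Step 2
Reactants: 2 (3S)-3,4-bis[(tert-butyldimethylsilyl)oxy]but-1-ene
Product: 3 (2S)-2-[(tert-butyldimethylsilyl)oxy]but-3-en-1-ol
Conditions: HF·pyridine, pyridine, THF, 0 °C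
Reagents that add atoms: none
Why: Selective desilylation should work because the unhindered primary silyl ether is cleaved by buffered fluoride much faster than the secondary allylic one.

Step 3
Reactants: 3 (2S)-2-[(tert-butyldimethylsilyl)oxy]but-3-en-1-ol
Product: 4 (2S)-2-[(tert-butyldimethylsilyl)oxy]but-3-enal
Conditions: Dess–Martin periodinane, CH2Cl2, 0 °C to rt; filtered and used at once
Reagents that add atoms: none
Why: Dess–Martin oxidation gives the aldehyde under neutral conditions, chosen because the alpha-silyloxy beta,gamma-unsaturated aldehyde would epimerise or slip into conjugation under amine bases.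

Step 4
Reactants: 5 methyl (triphenylphosphoranylidene)acetate; 6 allyl bromide
Product: 8 methyl 2-(triphenylphosphoranylidene)pent-4-enoate, via phosphonium bromide 7 (not isolated)
Conditions: EtOAc, reflux; then aq NaOH, CH2Cl2, 0 °C
Reagents that add atoms: none
Why: C-Alkylation of the ester-stabilised phosphorane by the allylic bromide gives the phosphonium salt, whose remaining acidic alpha-hydrogen is removed by hydroxide to give the alpha-allyl ylide (ylide alkylation–deprotonation).

Step 5
Reactants: 4 (2S)-2-[(tert-butyldimethylsilyl)oxy]but-3-enal; 8 methyl 2-(triphenylphosphoranylidene)pent-4-enoate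
Product: 10 methyl (3S)-3-[(tert-butyldimethylsilyl)oxy]cyclohexa-1,4-diene-1-carboxylate, via triene ester 9 (not isolated)
Conditions: CH2Cl2, rt to 40 °C, 4 in slight excess until 8 is consumed; then same flask: dilution with CH2Cl2, second-generation Hoveyda–Grubbs catalyst [1,3-bis(2,4,6-trimethylphenyl)imidazolidin-2-ylidene]dichloro(2-isopropoxybenzylidene)ruthenium, RuCl2(C21H26N2)(C10H12O) (5 mol%), 1,4-benzoquinone (10 mol%), 40 °C, argon sparge
Reagents that add atoms: none
Why: The non-basic ester-stabilised ylide 8 adds to aldehyde 4 through an oxaphosphetane that collapses to triphenylphosphine oxide and the E-enoate 9 (Wittig olefination), creating C1=C2 with the C3 carbinol chain and the C6 allyl group cis to each other; the ruthenium alkylidene then takes the two monosubstituted terminal alkenes of 9 through a [2+2]/cycloreversion sequence that expels ethylene and joins C4 to C5 (ring-closing metathesis). The closest known reaction types are the Wittig reaction of alpha-alkoxy aldehydes with alpha-alkyl ester ylides and the ring-closing metathesis of 1,4,7-trienes to cyclohexa-1,4-dienes, run here as a one-flask olefination–metathesis sequence. The six-membered carbocycle is closed by ring-closing olefin metathesis between the vinyl group on C3 and the allyl terminus, so the new ring alkene C4=C5 is necessarily cis. No new stereocentre is formed: C3 is carried over from 1 and should survive because the olefination needs no base and the metathesis does not touch the allylic C–O bond, while C4–C5 is made at the alkene level so that C4 and C5 can later be set from C3. The step needs E geometry at C1=C2, which the alpha-substituted stabilised ylide secures and without which the two termini cannot meet, and it needs metathesis at the terminal alkenes only, which the trisubstituted, ester-deactivated C1=C2 bond secures. Benzoquinone, added only after the ylide is spent, is there to suppress ruthenium hydride isomerisation of the skipped diene, the main side process.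

Step 6
Reactants: 10 methyl (3S)-3-[(tert-butyldimethylsilyl)oxy]cyclohexa-1,4-diene-1-carboxylate
Product: 11 methyl (3S)-3-hydroxycyclohexa-1,4-diene-1-carboxylate
Conditions: TBAF, AcOH (1:1), THF, 0 °C; used directly
Reagents that add atoms: none
Why: Fluoride-mediated desilylation, buffered with acetic acid so that neither base-induced 1,4-elimination nor acid-induced ionisation of the bis-allylic alcohol leads to the benzoate, should free the directing hydroxyl with the stereocentre untouched.

Step 7
Reactants: 11 methyl (3S)-3-hydroxycyclohexa-1,4-diene-1-carboxylate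
Product: 12 methyl (3R,4R,5S)-4,5-epoxy-3-hydroxycyclohex-1-ene-1-carboxylate (epoxide oxygen cis to the hydroxyl)
Conditions: VO(acac)2 (cat.), t-BuOOH (decane solution), CH2Cl2, 0 °C
Reagents that add atoms: tert-butyl hydroperoxide, CC(C)(C)OO
Why: In this hydroxyl-directed, vanadium-catalysed epoxidation the vanadate ester of the C3 alcohol should deliver the peroxide oxygen to the same face of the neighbouring electron-rich C4=C5 bond (the enoate C1=C2 is deactivated), which sets C4 with its oxygen cis to O3.

Step 8
Reactants: 12 methyl (3R,4R,5S)-4,5-epoxy-3-hydroxycyclohex-1-ene-1-carboxylate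
Product: 13 methyl (3R,4S,5S)-3-acetoxy-4,5-epoxycyclohex-1-ene-1-carboxylate
Conditions: Ac2O, pyridine, DMAP (cat.), CH2Cl2, 0 °C
Reagents that add atoms: acetic anhydride, CC(=O)OC(C)=O
Why: Standard O-acetylation (DMAP-catalysed acyl transfer) installs the C3 acetate of the target and blocks O3 before the epoxide is opened.

Step 9
Reactants: 13 methyl (3R,4S,5S)-3-acetoxy-4,5-epoxycyclohex-1-ene-1-carboxylate; 14 (2R)-2-methylbutanoic acid
Product: 15 methyl (3R,4S,5R)-3-acetoxy-4-hydroxy-5-{[(2R)-2-methylbutanoyl]oxy}cyclohex-1-ene-1-carboxylate
Conditions: Co(salen)OAc, Co(C36H52N2O2)(OAc) with salen = N,N'-bis(3,5-di-tert-butylsalicylidene)cyclohexane-1,2-diamine dianion (5 mol%), i-Pr2NEt, t-BuOMe, rt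
Reagents that add atoms: none
Why: In this cobalt–salen-catalysed SN2 opening of an epoxide by a carboxylic acid (trans-diaxial geometry) attack should go to C5, the oxirane carbon remote from the bulky, inductively deactivating acetoxy-bearing C3, with inversion, which sets C5 (R) trans to the retained C4 oxygen.

Step 10
Reactants: 15 methyl (3R,4S,5R)-3-acetoxy-4-hydroxy-5-{[(2R)-2-methylbutanoyl]oxy}cyclohex-1-ene-1-carboxylate; 14 (2R)-2-methylbutanoic acid
Product: 16 methyl (3R,4S,5R)-3-acetoxy-4,5-bis{[(2R)-2-methylbutanoyl]oxy}cyclohex-1-ene-1-carboxylate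
Conditions: DCC, DMAP (cat.), CH2Cl2, 0 °C to rt
Reagents that add atoms: none
Why: Carbodiimide/DMAP esterification (Steglich esterification) of the hindered C4 hydroxyl with the same acid should complete the target, since no ring stereocentre is touched and the alpha-branched acid is not prone to racemise under carbodiimide activation.

Compound list
1 | (2S)-but-3-ene-1,2-diol | C=C[C@H](O)CO | starting material
2 | (3S)-3,4-bis[(tert-butyldimethylsilyl)oxy]but-1-ene | C=C[C@H](O[Si](C)(C)C(C)(C)C)CO[Si](C)(C)C(C)(C)C | intermediate
3 | (2S)-2-[(tert-butyldimethylsilyl)oxy]but-3-en-1-ol | C=C[C@H](O[Si](C)(C)C(C)(C)C)CO | intermediate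
4 | (2S)-2-[(tert-butyldimethylsilyl)oxy]but-3-enal | C=C[C@H](O[Si](C)(C)C(C)(C)C)C=O | intermediate
5 | methyl (triphenylphosphoranylidene)acetate | COC(=O)C=P(c1ccccc1)(c1ccccc1)c1ccccc1 | starting material
6 | allyl bromide | C=CCBr | starting material
7 | (1-methoxy-1-oxopent-4-en-2-yl)triphenylphosphonium bromide | C=CCC(C(=O)OC)[P+](c1ccccc1)(c1ccccc1)c1ccccc1.[Br-] | intermediate
8 | methyl 2-(triphenylphosphoranylidene)pent-4-enoate | C=CCC(C(=O)OC)=P(c1ccccc1)(c1ccccc1)c1ccccc1 | intermediate
9 | methyl (2E,4S)-4-[(tert-butyldimethylsilyl)oxy]-2-(prop-2-en-1-yl)hexa-2,5-dienoate | C=CC/C(C(=O)OC)=C\[C@@H](O[Si](C)(C)C(C)(C)C)C=C | intermediate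
10 | methyl (3S)-3-[(tert-butyldimethylsilyl)oxy]cyclohexa-1,4-diene-1-carboxylate | COC(=O)C1=C[C@@H](O[Si](C)(C)C(C)(C)C)C=CC1 | intermediate
11 | methyl (3S)-3-hydroxycyclohexa-1,4-diene-1-carboxylate | COC(=O)C1=C[C@@H](O)C=CC1 | intermediate
12 | methyl (3R,4R,5S)-4,5-epoxy-3-hydroxycyclohex-1-ene-1-carboxylate | O[C@@H]1C=C(C(=O)OC)C[C@@H]2O[C@H]12 | intermediate
13 | methyl (3R,4S,5S)-3-acetoxy-4,5-epoxycyclohex-1-ene-1-carboxylate | CC(=O)O[C@@H]1C=C(C(=O)OC)C[C@@H]2O[C@H]12 | intermediate
14 | (2R)-2-methylbutanoic acid | CC[C@@H](C)C(=O)O | starting material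
15 | methyl (3R,4S,5R)-3-acetoxy-4-hydroxy-5-{[(2R)-2-methylbutanoyl]oxy}cyclohex-1-ene-1-carboxylate | O[C@@H]1[C@H](OC(C)=O)C=C(C(=O)OC)C[C@H]1OC(=O)[C@H](C)CC | intermediate
16 | methyl (3R,4S,5R)-3-acetoxy-4,5-bis{[(2R)-2-methylbutanoyl]oxy}cyclohex-1-ene-1-carboxylate | CC[C@@H](C)C(=O)O[C@@H]1[C@H](OC(C)=O)C=C(C(=O)OC)C[C@H]1OC(=O)[C@H](C)CC | target

Total step count: 10. Longest linear sequence: 9 steps (steps 1, 2, 3, 5, 6, 7, 8, 9, 10).

Steps most likely to fail

Step 5. The one-flask sequence may suffer from ruthenium-hydride-induced migration of the skipped diene, from loss of silanol with aromatisation to the benzoate, or from inhibition of the metathesis catalyst by phosphorus residues. The fallback separates the two bond formations and changes both the phosphorus reagent and the metathesis metal. It sets out from 6 and 4. Trimethyl phosphonoacetate would be alkylated with 6 (NaH, THF) to methyl 2-(dimethoxyphosphoryl)pent-4-enoate F1. A Horner–Wadsworth–Emmons reaction of F1 with 4 (LiCl, i-Pr2NEt, MeCN, 0 °C) should give triene 9, here isolated and freed from phosphorus by-products and any Z isomer. Ring closure of pure 9 with the hydride-free molybdenum imido alkylidene Mo(=CHCMe2Ph)(=N-2,6-i-Pr2C6H3)[OCMe(CF3)2]2 in benzene at rt comes back to the route at 10.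

Step 7 (together with the desilylation before it). The bis-allylic alcohol 11 may lose water and aromatise during desilylation or epoxidation, or the peroxide may be delivered to the wrong face or oxidise the carbinol.

Step 9. The carboxylate may attack C4 as well as C5, and the acetyl group may migrate from O3 to the newly freed cis hydroxyl on C4, scrambling the ester positions. The fallback opens the epoxide before any acetate is present and places the acetate by a different principle; it sets out from 12. Opening of the free epoxy alcohol 12 with 14 mediated by Ti(O-i-Pr)4 (CH2Cl2, rt), where chelation between hydroxyl and oxirane steers attack to C5, should give methyl (3R,4R,5R)-3,4-dihydroxy-5-{[(2R)-2-methylbutanoyl]oxy}cyclohex-1-ene-1-carboxylate F2. Trimethyl orthoacetate with catalytic camphorsulfonic acid would convert the cis-3,4-diol into the cyclic 3,4-O-(1-methoxyethylidene) orthoester F3. Mild aqueous acetic acid should open this to the ester on the pseudoaxial oxygen O3, which comes back to the route at 15.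

Further compounds
F1 | step 5 | methyl 2-(dimethoxyphosphoryl)pent-4-enoate | C=CCC(C(=O)OC)P(=O)(OC)OC
F2 | step 9 | methyl (3R,4R,5R)-3,4-dihydroxy-5-{[(2R)-2-methylbutanoyl]oxy}cyclohex-1-ene-1-carboxylate | O[C@@H]1[C@H](O)C=C(C(=O)OC)C[C@H]1OC(=O)[C@H](C)CC
F3 | step 9 | 3,4-O-(1-methoxyethylidene) orthoester of F2 (both epimers at the orthoester carbon) | COC1(C)O[C@@H]2C=C(C(=O)OC)C[C@@H](OC(=O)[C@H](C)CC)[C@@H]2O1
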